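Beta and epsilon both carry 0.12 mol%, so no order in initiator can come from a change of loading; it has to come through the solid substrate, which gives beta an [initiator] 3.00 times that of epsilon.

| setting | beta | epsilon | oak | larch | alder | cedar | birch |
|---|---|---|---|---|---|---|---|
| solid substrate | 0.015 M | 0.0050 M | 0.010 M | 0.010 M | 0.010 M | 0.010 M | 0.010 M |
| gas | 3.6 mM (held) | 3.6 mM (held) | 3.6 mM (held) | 3.6 mM (held) | 3.6 mM (held) | 3.6 mM (held) | 3.6 mM (held) |
| initiator | 0.12 mol% | 0.12 mol% | 0.12 mol% | 0.25 mol% | 0.5 mol% | 1 mol% | 2 mol% |
| remark | run made earlier | run made earlier |  |  |  |  |  |
| time |  |  | 40 h | 40 h | 40 h | 40 h | 40 h |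

| run | time / h | target / % | solid substrate / % |
|---|---|---|---|
| beta | 1.00 | 0.3 | 95.2 |
| beta | 1.50 | 1.0 | 94.8 |
| beta | 2.50 | 0.5 | 94.4 |
| beta | 4.00 | 0.9 | 94.4 |
| beta | 6.00 | 2.5 | 93.4 |
| beta | 10.0 | 3.4 | 91.6 |
| beta | 15.0 | 4.7 | 91.2 |
| epsilon | 0.833 | 0 | 86.9 |
| epsilon | 2.00 | 2.2 | 84.8 |
| epsilon | 4.00 | 3.3 | 83.1 |
| epsilon | 6.00 | 4.0 | 82.0 |
| epsilon | 8.00 | 4.7 | 80.7 |
| epsilon | 12.0 | 6.3 | 78.8 |
| epsilon | 15.0 | 7.7 | 78.5 |

(readings scatter by 0.5 percentage points)

- a species is counted by the solid substrate in it: one ended chains A counts as two
- given per volume of solution although it is solid: solid substrate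
- at the start none of reagent is dissolved
- on the list of suspects stand: initiator -> 2 initiating radical; starting material + initiating radical -> capped initiator + first chain carrier; reagent + first chain carrier <-> target + second chain carrier; starting material + second chain carrier -> by-product + first chain carrier; 2 first chain carrier -> ended chains A; 2 second chain carrier -> ended chains B; gas <-> reagent; target -> over-reaction product; solid substrate <-> starting material
- at the start none of the solid substrate is in solution
- "hardly changes" means that all values lie within two and a half points (for a concentration: within two and a half percent of the largest)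

1. amount of target at the end, in percent of the solid substrate charged for oak, larch, alder, cedar, birch, in this order
2. how the row runs (rises all the way / rises, then falls / hardly changes / falls all the way / falls, then rises)

Two chemists read these runs differently. The first takes the flask as one first-order step in solid substrate: percent reacted at a given time then owes nothing to the loading, and the row hardly changes. The second takes it as a radical chain under steady-state termination, with the rate following a power of [initiator].

At the first reading the solid is down by 0.720 mM in beta and 0.655 mM in epsilon, so [starting material] stands about alike in the two runs. Yet at 15.0 h beta holds 0.705 mM of target and epsilon 0.385 mM. The second chemist takes the logarithm of that ratio over the logarithm of the [initiator] ratio and calls it the chain order n, the percent change of target per percent change of [initiator]. It reads 0.551, a reading that carries the scatter of both points.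

At fixed solid substrate and fixed time, n turns a loading ratio into a target ratio, so my own reckoning puts birch over oak at 4.71. The first chemist must explain why the percentages themselves part by 3 percentage points, against a scatter of 0.5 points, but still holds to a flat row.

The forecast sides with the chain: 12%, 17%, 24%, 33%, 45%, and the row rises all the way, with the words “Solid never runs out, so the row keeps rising”. Its birch over oak is 3.75, lower than my 4.71.

The simulation gives 7.42%, 10.8%, 15.4%, 22.2%, 32.0%, and the row rises all the way. The forecast's level stands 1.62 times the simulated one at oak.

    initiator → 2 initiating radical (k = 0.160 h⁻¹)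
    starting material + initiating radical → capped initiator + first chain carrier (k = 5.10 × 10⁵ M⁻¹ s⁻¹)
    reagent + first chain carrier ⇌ target + second chain carrier (K = 3.30, k = 18000 M⁻¹ s⁻¹)
    starting material + second chain carrier → by-product + first chain carrier (k = 3.20 × 10⁷ M⁻¹ h⁻¹)
    2 first chain carrier → ended chains A (k = 1.90 × 10⁶ M⁻¹ s⁻¹)
    2 second chain carrier → ended chains B (k = 6.70 × 10⁷ M⁻¹ s⁻¹)
    gas ⇌ reagent, rate k7*(csat - [reagent]) (kL = 0.420 h⁻¹)
    target → over-reaction product (k = 1.70 × 10⁻⁴ h⁻¹)
    solid substrate ⇌ starting material, rate k9*(cs9 - [starting material]) while solid is left; crystals form when [starting material] > cs9 (solubility = 0.690 mM, k = 3.80 h⁻¹)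

Birch over oak is 4.31, an order of 0.519, and n carried from oak to larch gives 11.1% against 10.8%.  The flat view holds for starting material: 6.89% in oak, 6.87% in birch. Oak's initiator has a half-life by its decay step of 4.3 h at 2.14 h, shorter than the 40 h of the run, while target's half-life by over-reaction alone, 170 d, is far longer. At 40.0 h oak keeps 0.166% of its initiator charge, initiator being the first to run out, the limiting reagent, and target reads 7.42% there and 7.28% at 400 h.

The readings were computed from invented constants; the scatter is artificial.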